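**Assumption:** the SMILES has no stereocentre and no stereogenic double bond, so kazinol D is achiral and needs no stereocontrol; 4-allylcatechol is taken as a catalogue chemical.

## Retrosynthetic overview

1. Kazinol D is cut at the ring A–CH2 bond of the propane linker: B-alkyl Suzuki–Miyaura coupling of the 9-BBN adduct of a 6-allylchroman (ring B fragment) with a 4-iodoresorcinol (ring A fragment).
2. The ring B fragment comes from Stille prenylation of a 5-bromide, made by para-bromination of 6-allyl-2,2-dimethylchroman-8-ol.
3. The chroman, the only ring made, is formed first: titanium-templated ortho-prenylation of free 4-allylcatechol with isoprene, then ring closure by C–O bond formation at the same oxygen.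
4. The ring A fragment comes from resorcinol by O-prenylation, ortho-iodination (blocks the para position and provides the coupling handle) and aromatic Claisen rearrangement to the 1,1-dimethylallyl group.
5. Both benzene rings are bought; no ring other than the chroman is constructed.

## Route

**Step 1**
Reactants: 1 4-allylcatechol; 2 isoprene
Product: 4 6-allyl-2,2-dimethylchroman-8-ol, via 5-allyl-3-prenylcatechol 3 (not isolated)
Conditions: Ti(O-i-Pr)4 (10 mol %), xylene, 120 °C, i-PrOH distilled off; then isoprene (1.5 equiv), sealed tube, 110 °C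
Reagents that add atoms: none
Why: Proposed new method: 1 displaces i-PrOH to give a catecholate of tetravalent titanium whose Ti-bound catechol O–H acts as a Lewis-acid-assisted Brønsted acid and protonates isoprene inside the coordination sphere; the prenyl cation collapses on the ortho carbon beside the metal-bound oxygen (unhindered C6, not C3 flanked by the allyl group, not the remote para C5) to give 3; Markovnikov re-protonation of the prenyl alkene then lets the neighbouring Ti–O oxygen trap the tertiary cation, closing the chroman by C–O bond formation, and the product, now only a hindered monodentate phenoxide, is displaced by fresh 1, which gives turnover and prevents a second annulation; the closest known reaction types are the Ti(O2C6H4)2-catalysed ortho-tert-butylation of catechol with isobutene and the H3PO4- or Al(OPh)3-mediated phenol–isoprene chroman annulation, neither shown for site-selective mono-annulation of a free unsymmetrical catechol.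

**Step 2**
Reactants: 4 6-allyl-2,2-dimethylchroman-8-ol
Product: 5 6-allyl-5-bromo-2,2-dimethylchroman-8-ol
Conditions: NBS (1.0 equiv), MeCN, −20 °C to 0 °C, dark
Reagents that add atoms: N-bromosuccinimide (NBS), O=C1CCC(=O)N1Br
Why: Electrophilic aromatic bromination of a phenol in a polar solvent goes para to the free OH (C5; compare guaiacol and 3,5-dimethylphenol) and is much faster than attack on the unactivated terminal allyl alkene.

**Step 3**
Reactants: 5 6-allyl-5-bromo-2,2-dimethylchroman-8-ol; 6 tributyl(3-methylbut-2-en-1-yl)stannane
Product: 7 6-allyl-2,2-dimethyl-5-(3-methylbut-2-en-1-yl)chroman-8-ol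
Conditions: Pd(PPh3)4 (5 mol %), DMF, 100 °C
Reagents that add atoms: none
Why: Stille coupling under neutral conditions tolerates the free phenol, and reductive elimination from the allyl–palladium intermediate occurs at the less substituted terminus, giving the linear prenyl group.

**Step 4**
Reactants: 8 resorcinol; 9 prenyl bromide
Product: 10 3-[(3-methylbut-2-en-1-yl)oxy]phenol
Conditions: resorcinol (3 equiv), K2CO3 (1.1 equiv), acetone, reflux
Reagents that add atoms: none
Why: Williamson etherification with excess diol gives mainly the mono-ether, and K2CO3 in acetone favours O- over C-alkylation.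

**Step 5**
Reactants: 10 3-[(3-methylbut-2-en-1-yl)oxy]phenol
Product: 11 2-iodo-5-[(3-methylbut-2-en-1-yl)oxy]phenol
Conditions: I2 (1.0 equiv), NaHCO3 (1.2 equiv), THF–H2O 1:1, 0 °C
Reagents that add atoms: iodine, II
Why: Electrophilic aromatic iodination of the phenoxide occurs at the position ortho to OH and para to the ether oxygen (as with 3-methoxyphenol) and is far faster than iodination of the prenyl alkene.

**Step 6**
Reactants: 11 2-iodo-5-[(3-methylbut-2-en-1-yl)oxy]phenol
Product: 13 4-iodo-6-(2-methylbut-3-en-2-yl)benzene-1,3-diol, via ortho-dienone 12 (not isolated)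
Conditions: EtOH–H2O 4:1, 135 °C, sealed tube
Reagents that add atoms: none
Why: Water-accelerated aromatic Claisen [3,3] rearrangement delivers the inverted 1,1-dimethylallyl group to the less hindered ortho carbon (not the one between the two oxygens), and the iodine at the para position blocks any Cope relay.

**Step 7**
Reactants: 7 6-allyl-2,2-dimethyl-5-(3-methylbut-2-en-1-yl)chroman-8-ol; 13 4-iodo-6-(2-methylbut-3-en-2-yl)benzene-1,3-diol
Product: 15 kazinol D, via B-alkyl-9-BBN adduct 14 (not isolated)
Conditions: 7, 9-BBN (2.2 equiv), THF, 0 °C to rt; then 3 M aq NaOH (5 equiv, degassed), 13 (1.0 equiv), Pd(dppf)Cl2 (5 mol %), THF, 65 °C; aq NH4Cl work-up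
Reagents that add atoms: none
Why: 9-BBN hydroborates only the terminal allyl alkene anti-Markovnikov (one equivalent is used up by the phenol, the trisubstituted prenyl alkene is inert), the aqueous base destroys excess B–H before 13 is added, and B-alkyl Suzuki–Miyaura coupling with the aryl iodide forms the 1,3-diarylpropane.

## Compound list

1 | 4-allylcatechol (4-(prop-2-en-1-yl)benzene-1,2-diol) | C=CCc1ccc(O)c(O)c1 | starting material
2 | isoprene (2-methylbuta-1,3-diene) | C=CC(C)=C | starting material
3 | 5-allyl-3-prenylcatechol (5-allyl-3-(3-methylbut-2-en-1-yl)benzene-1,2-diol; present as its titanium catecholate) | C=CCc1cc(O)c(O)c(CC=C(C)C)c1 | intermediate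
4 | 6-allyl-2,2-dimethylchroman-8-ol | C=CCc1cc(O)c2OC(C)(C)CCc2c1 | intermediate
5 | 6-allyl-5-bromo-2,2-dimethylchroman-8-ol | C=CCc1cc(O)c2OC(C)(C)CCc2c1Br | intermediate
6 | tributyl(3-methylbut-2-en-1-yl)stannane (prenyltributyltin) | CCCC[Sn](CCCC)(CCCC)CC=C(C)C | starting material
7 | 6-allyl-2,2-dimethyl-5-(3-methylbut-2-en-1-yl)chroman-8-ol | C=CCc1cc(O)c2OC(C)(C)CCc2c1CC=C(C)C | intermediate
8 | resorcinol (benzene-1,3-diol) | Oc1cccc(O)c1 | starting material
9 | prenyl bromide (1-bromo-3-methylbut-2-ene) | CC(C)=CCBr | starting material
10 | 3-[(3-methylbut-2-en-1-yl)oxy]phenol | CC(C)=CCOc1cccc(O)c1 | intermediate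
11 | 2-iodo-5-[(3-methylbut-2-en-1-yl)oxy]phenol | CC(C)=CCOc1ccc(I)c(O)c1 | intermediate
12 | ortho-dienone: 3-hydroxy-4-iodo-6-(2-methylbut-3-en-2-yl)cyclohexa-2,4-dien-1-one | C=CC(C)(C)C1C=C(I)C(O)=CC1=O | intermediate
13 | 4-iodo-6-(2-methylbut-3-en-2-yl)benzene-1,3-diol | C=CC(C)(C)c1cc(I)c(O)cc1O | intermediate
14 | B-alkyl-9-BBN adduct: 9-{3-[8-(9-borabicyclo[3.3.1]nonan-9-yloxy)-2,2-dimethyl-5-(3-methylbut-2-en-1-yl)chroman-6-yl]propyl}-9-borabicyclo[3.3.1]nonane | CC(C)=CCc1c(CCCB2C3CCCC2CCC3)cc(OB2C3CCCC2CCC3)c2OC(C)(C)CCc12 | intermediate
15 | kazinol D: 4-{3-[8-hydroxy-2,2-dimethyl-5-(3-methylbut-2-en-1-yl)chroman-6-yl]propyl}-6-(2-methylbut-3-en-2-yl)benzene-1,3-diol | C=CC(C)(C)c1cc(CCCc2cc(O)c3c(c2CC=C(C)C)CCC(C)(C)O3)c(O)cc1O | target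

## Summary and risk

Total step count: 7. Longest linear sequence: 4 steps (1 → 2 → 3 → 7, or 4 → 5 → 6 → 7).

**Steps most likely to fail**

Step 1 (the proposed new annulation). The risks are para C-prenylation at C5, attack at the hindered C3, a second annulation at C7 of the product, and isoprene oligomerisation. The fallback uses known chemistry and sets out from isoprene 2, with bought eugenol F1 taking the place of 1. Its single free OH fixes the regiochemistry in a classical acid-catalysed phenol–isoprene annulation (85% H3PO4, xylene, 30 °C), giving 6-allyl-8-methoxy-2,2-dimethylchroman F2. The methyl ether is then cleaved with NaSEt in DMF at 130 °C, and the route is rejoined at 4 (one step longer).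

Step 3 (Stille prenylation). The bromide is flanked by two ortho substituents and is electron-rich, so oxidative addition may be slow, and allyl isomerisation or branched coupling could intrude. The fallback replaces palladium coupling with organolithium/copper allylation and sets out from 5. Silylation (t-BuMe2SiCl, imidazole, DMF) gives tert-butyldimethylsilyl ether F3. Bromine–lithium exchange (t-BuLi, 2.1 equiv, THF, −78 °C) gives aryllithium F4, which is alkylated with prenyl bromide 9 in the presence of CuBr·SMe2 to give 5-prenyl silyl ether F5. Bu4NF in THF removes the silyl group and the route is rejoined at 7.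

Step 7 (hydroboration/B-alkyl Suzuki union). The iodoresorcinol 13 is very electron-rich as its dianion and may undergo slow oxidative addition or protodeiodination, and it carries a vinyl group. The fallback moves the Claisen rearrangement to the end and sets out from 7 and 11. Borane 14, made as in step 7, is coupled with the simpler mono-phenol iodide 11 (Pd(dppf)Cl2, aq NaOH, THF, 65 °C) to give prenyl ether F6. Heating F6 (EtOH–H2O 4:1, 135 °C, sealed tube) effects the aromatic Claisen rearrangement at the only unhindered ortho position, with the para position blocked by the propyl chain. The route is rejoined at the target 15.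

## Further compounds

F1 | step 1 | eugenol (4-allyl-2-methoxyphenol, bought) | COc1cc(CC=C)ccc1O
F2 | step 1 | 6-allyl-8-methoxy-2,2-dimethylchroman | C=CCc1cc(OC)c2OC(C)(C)CCc2c1
F3 | step 3 | [(6-allyl-5-bromo-2,2-dimethylchroman-8-yl)oxy](tert-butyl)dimethylsilane | C=CCc1cc(O[Si](C)(C)C(C)(C)C)c2OC(C)(C)CCc2c1Br
F4 | step 3 | [6-allyl-8-(tert-butyldimethylsilyloxy)-2,2-dimethylchroman-5-yl]lithium | [Li]c1c(CC=C)cc(O[Si](C)(C)C(C)(C)C)c2OC(C)(C)CCc12
F5 | step 3 | {[6-allyl-2,2-dimethyl-5-(3-methylbut-2-en-1-yl)chroman-8-yl]oxy}(tert-butyl)dimethylsilane | C=CCc1cc(O[Si](C)(C)C(C)(C)C)c2OC(C)(C)CCc2c1CC=C(C)C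
F6 | step 7 | 2-{3-[8-hydroxy-2,2-dimethyl-5-(3-methylbut-2-en-1-yl)chroman-6-yl]propyl}-5-[(3-methylbut-2-en-1-yl)oxy]phenol | CC(C)=CCOc1ccc(CCCc2cc(O)c3c(c2CC=C(C)C)CCC(C)(C)O3)c(O)c1
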